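**Retrosynthetic overview**

- Both CO2H groups are carried as benzyl-protected CH2OH and unveiled last (debenzylation, then double oxidation).
- Ring B (the trisubstituted C2=C3 olefin) is closed last by ring-closing metathesis of a vinyl group and a methallyl group held cis on ring A.
- The quaternary C-4a and the adjacent C-4 centre are set together by an Ireland–Claisen rearrangement of a ring A cyclohexenyl ester of the side-arm acid (fragment 2); the same step places the ring A olefin.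
- Ring A is made first from (S)-citronellal and methyl vinyl ketone by asymmetric Michael addition and intramolecular aldol condensation, then α′-methallylation, BnOCH2Li addition, oxidative enone transposition and Luche reduction.
- Fragment 2 comes from trans-cyclohexane-1,4-diyldimethanol via an alkyne, Negishi carboalumination/oxirane opening and oxidation. Ring order: ring A (aldol), then ring B (metathesis).

Assumption: (S)-citronellal and pure trans-cyclohexane-1,4-diyldimethanol are bought as single isomers. Target locants: C-1 to C-4 = ring B, C-5 to C-8 = ring A, C-4a carries CO2H; the SMILES corresponds to (4R,4aR,7R,8aR), side chain 2S, E olefin, trans-1,4-cyclohexane.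

**Route**

Step 1
Reactants: 1 (S)-citronellal; 2 methyl vinyl ketone
Product: 3 (2R,3S)-3,7-dimethyl-2-(3-oxobutyl)oct-6-enal
Conditions: (R)-2-(methoxydiphenylmethyl)pyrrolidine (5 mol %), ethyl 3,4-dihydroxybenzoate (20 mol %), neat, 4 °C, 36 h
Reagents that add atoms: none
Why: Enamine-catalysed asymmetric Michael addition in which the (R)-diarylprolinol ether shields one face of the E-enamine of 1, so the enone adds to give the 2R centre under catalyst control while the 3S centre of citronellal is untouched.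

Step 2
Reactants: 3 (2R,3S)-3,7-dimethyl-2-(3-oxobutyl)oct-6-enal
Product: 4 (4R)-4-[(2S)-6-methylhept-5-en-2-yl]cyclohex-2-en-1-one
Conditions: LiOH·H2O (0.3 equiv), i-PrOH, rt
Reagents that add atoms: none
Why: Intramolecular aldol condensation closes ring A, because only attack of the methyl-ketone enolate on the aldehyde gives a six-membered ring, and dehydration leaves the former aldehyde α-centre intact as C-4.

Step 3
Reactants: 4 (4R)-4-[(2S)-6-methylhept-5-en-2-yl]cyclohex-2-en-1-one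
Product: 6 (4R,6R)-6-(2-methylprop-2-en-1-yl)-4-[(2S)-6-methylhept-5-en-2-yl]cyclohex-2-en-1-one, via lithium dienolate 5 (not isolated)
Conditions: LiN(i-Pr)2, THF, −78 °C; then 3-bromo-2-methylprop-1-ene, DMPU, −78 → −40 °C
Reagents that add atoms: 3-bromo-2-methylprop-1-ene, CC(=C)CBr
Why: Kinetic α′-enolate alkylation in which the cross-conjugated dienolate is attacked axially by the allylic bromide on the face anti to the C-4 side chain, giving the trans-4,6 (6R) product.

Step 4
Reactants: 7 tributyltin hydride; 8 benzyl chloromethyl ether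
Product: 10 [(benzyloxy)methyl]tributylstannane, via tributylstannyllithium 9 (not isolated)
Conditions: LiN(i-Pr)2, THF, 0 °C; then 8, −78 °C → rt
Reagents that add atoms: none
Why: Stannyl anion alkylation (SN2 on the α-chloro ether) gives the α-alkoxymethylstannane that serves as a hydroxymethyl anion equivalent.

Step 5
Reactants: 6 (4R,6R)-6-(2-methylprop-2-en-1-yl)-4-[(2S)-6-methylhept-5-en-2-yl]cyclohex-2-en-1-one; 10 [(benzyloxy)methyl]tributylstannane
Product: 12 (1S,4R,6R)-1-[(benzyloxy)methyl]-6-(2-methylprop-2-en-1-yl)-4-[(2S)-6-methylhept-5-en-2-yl]cyclohex-2-en-1-ol (major C-1 epimer), via benzyloxymethyllithium 11 (not isolated)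
Conditions: 10, n-BuLi, THF, −78 °C, 10 min; then 6, −78 °C; H2O
Reagents that add atoms: none
Why: Tin–lithium exchange followed by 1,2-addition of the α-alkoxyorganolithium to the enone carbonyl anti to the axial methallyl group; the new carbinol centre is erased in step 6, so its epimer ratio does not matter.

Step 6
Reactants: 12 (1S,4R,6R)-1-[(benzyloxy)methyl]-6-(2-methylprop-2-en-1-yl)-4-[(2S)-6-methylhept-5-en-2-yl]cyclohex-2-en-1-ol
Product: 13 (4R,6R)-3-[(benzyloxy)methyl]-4-(2-methylprop-2-en-1-yl)-6-[(2S)-6-methylhept-5-en-2-yl]cyclohex-2-en-1-one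
Conditions: pyridinium chlorochromate (C5H5NH)[CrO3Cl] (3 equiv), 4 Å molecular sieves, CH2Cl2, rt
Reagents that add atoms: pyridinium chlorochromate, [O-][Cr](=O)(=O)Cl.c1cc[nH+]cc1
Why: Dauben–Babler oxidative 1,3-transposition in which the tertiary allylic chromate ester undergoes a [3,3] shift and is oxidised by hexavalent chromium to the transposed enone (the new carbonyl oxygen comes from the chromate), leaving C-4 and C-6 untouched.

Step 7
Reactants: 13 (4R,6R)-3-[(benzyloxy)methyl]-4-(2-methylprop-2-en-1-yl)-6-[(2S)-6-methylhept-5-en-2-yl]cyclohex-2-en-1-one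
Product: 14 (1R,4R,6R)-3-[(benzyloxy)methyl]-4-(2-methylprop-2-en-1-yl)-6-[(2S)-6-methylhept-5-en-2-yl]cyclohex-2-en-1-ol
Conditions: NaBH4, CeCl3·7H2O, MeOH, −78 °C
Reagents that add atoms: none
Why: Luche 1,2-reduction in which axial hydride attack anti to the pseudoaxial methallyl group gives the equatorial 1R alcohol, trans to the side chain and cis to the methallyl group.

Step 8
Reactants: 15 trans-cyclohexane-1,4-diyldimethanol
Product: 16 {trans-4-[(benzyloxy)methyl]cyclohexyl}methanol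
Conditions: NaH (1.0 equiv), BnBr (1.0 equiv), THF/DMF, 0 °C → rt
Reagents that add atoms: benzyl bromide, BrCc1ccccc1
Why: Williamson ether synthesis run to statistical mono-alkylation of the symmetrical diol, with unreacted diol recycled.

Step 9
Reactants: 16 {trans-4-[(benzyloxy)methyl]cyclohexyl}methanol
Product: 17 trans-4-[(benzyloxy)methyl]cyclohexane-1-carbaldehyde
Conditions: Dess–Martin periodinane, NaHCO3, CH2Cl2, 0 °C → rt
Reagents that add atoms: none
Why: Dess–Martin oxidation of the primary alcohol, giving an aldehyde whose trans (diequatorial) form is also the thermodynamically preferred epimer.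

Step 10
Reactants: 17 trans-4-[(benzyloxy)methyl]cyclohexane-1-carbaldehyde
Product: 18 trans-1-[(benzyloxy)methyl]-4-ethynylcyclohexane
Conditions: dimethyl (1-diazo-2-oxopropyl)phosphonate, K2CO3, MeOH, 0 °C → rt
Reagents that add atoms: dimethyl (1-diazo-2-oxopropyl)phosphonate, COP(=O)(OC)C(=[N+]=[N-])C(C)=O
Why: Seyferth–Gilbert homologation with the Ohira–Bestmann reagent converts the aldehyde into the terminal alkyne under mild base.

Step 11
Reactants: 18 trans-1-[(benzyloxy)methyl]-4-ethynylcyclohexane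
Product: 21 (3E)-4-{trans-4-[(benzyloxy)methyl]cyclohexyl}pent-3-en-1-ol, via alkenylalane 19 (not isolated), via lithium alanate 20 (not isolated)
Conditions: Me3Al (2.5 equiv), Cp2ZrCl2 (0.25 equiv), CH2Cl2, 0 °C → rt; then n-BuLi, THF/hexane, −78 °C; then oxirane, −78 → 0 °C; H2O
Reagents that add atoms: trimethylaluminium, C[Al](C)C; oxirane, C1CO1
Why: Negishi zirconium-catalysed carboalumination adds methyl and aluminium syn across the alkyne (methyl to the internal carbon), which fixes the E trisubstituted olefin, and the alanate then opens oxirane with retention of geometry.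

Step 12
Reactants: 21 (3E)-4-{trans-4-[(benzyloxy)methyl]cyclohexyl}pent-3-en-1-ol
Product: 22 (3E)-4-{trans-4-[(benzyloxy)methyl]cyclohexyl}pent-3-enal
Conditions: Dess–Martin periodinane, NaHCO3, CH2Cl2, 0 °C
Reagents that add atoms: none
Why: Buffered Dess–Martin oxidation stops at the β,γ-unsaturated aldehyde without moving the olefin into conjugation.

Step 13
Reactants: 22 (3E)-4-{trans-4-[(benzyloxy)methyl]cyclohexyl}pent-3-enal
Product: 23 (3E)-4-{trans-4-[(benzyloxy)methyl]cyclohexyl}pent-3-enoic acid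
Conditions: NaClO2, NaH2PO4, 2-methylbut-2-ene, t-BuOH/H2O, 0 °C → rt
Reagents that add atoms: sodium chlorite, [Na+].[O-]Cl=O
Why: Pinnick oxidation with a chlorine scavenger takes the aldehyde to the acid under conditions mild enough to leave the β,γ-olefin in place.

Step 14
Reactants: 14 (1R,4R,6R)-3-[(benzyloxy)methyl]-4-(2-methylprop-2-en-1-yl)-6-[(2S)-6-methylhept-5-en-2-yl]cyclohex-2-en-1-ol; 23 (3E)-4-{trans-4-[(benzyloxy)methyl]cyclohexyl}pent-3-enoic acid
Product: 24 (1R,4R,6R)-3-[(benzyloxy)methyl]-4-(2-methylprop-2-en-1-yl)-6-[(2S)-6-methylhept-5-en-2-yl]cyclohex-2-en-1-yl (3E)-4-{trans-4-[(benzyloxy)methyl]cyclohexyl}pent-3-enoate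
Conditions: DCC, DMAP (0.1 equiv), CH2Cl2, 0 °C → rt
Reagents that add atoms: none
Why: Steglich esterification joins the two fragments through the secondary allylic alcohol without touching any stereocentre.

Step 15
Reactants: 24 (1R,4R,6R)-3-[(benzyloxy)methyl]-4-(2-methylprop-2-en-1-yl)-6-[(2S)-6-methylhept-5-en-2-yl]cyclohex-2-en-1-yl (3E)-4-{trans-4-[(benzyloxy)methyl]cyclohexyl}pent-3-enoate
Product: 27 (2R,3E)-2-{(1R,4R,6R)-1-[(benzyloxy)methyl]-6-(2-methylprop-2-en-1-yl)-4-[(2S)-6-methylhept-5-en-2-yl]cyclohex-2-en-1-yl}-4-{trans-4-[(benzyloxy)methyl]cyclohexyl}pent-3-en-1-ol, via silyl ketene acetal 25 (not isolated), via trimethylsilyl ester 26 (not isolated)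
Conditions: LiN(i-Pr)2, Me3SiCl/Et3N, THF, −78 °C; then 65 °C; then LiAlH4, 0 °C → rt; H2O
Reagents that add atoms: none
Why: Ireland–Claisen rearrangement followed by hydride reduction, in which the suprafacial [3,3] shift transfers the C-1 carbinol configuration to the new quaternary carbon (cis to the methallyl group) and moves the olefin to its final ring A position, while the chair transition state of the E-silyl ketene acetal, with the alkenyl group axial and away from the ring, sets the adjacent tertiary centre.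

Step 16
Reactants: 27 the primary alcohol from step 15
Product: 28 (2R,3E)-2-{(1R,4R,6R)-1-[(benzyloxy)methyl]-6-(2-methylprop-2-en-1-yl)-4-[(2S)-6-methylhept-5-en-2-yl]cyclohex-2-en-1-yl}-4-{trans-4-[(benzyloxy)methyl]cyclohexyl}pent-3-enal
Conditions: Dess–Martin periodinane, NaHCO3, CH2Cl2, 0 °C
Reagents that add atoms: none
Why: Buffered Dess–Martin oxidation gives the α-branched β,γ-unsaturated aldehyde under non-epimerising conditions; it is used at once.

Step 17
Reactants: 28 the aldehyde from step 16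
Product: 29 (3R,4R,6R)-3-[(benzyloxy)methyl]-3-{(3R,4E)-5-{trans-4-[(benzyloxy)methyl]cyclohexyl}hexa-1,4-dien-3-yl}-4-(2-methylprop-2-en-1-yl)-6-[(2S)-6-methylhept-5-en-2-yl]cyclohex-1-ene
Conditions: Ph3PCH3Br, KN(SiMe3)2, THF, 0 °C; then 28, −78 → 0 °C
Reagents that add atoms: methyltriphenylphosphonium bromide, C[P+](c1ccccc1)(c1ccccc1)c1ccccc1.[Br-]
Why: Wittig methylenation with the salt-free ylide at low temperature converts the aldehyde into the vinyl group faster than the α-centre can enolise.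

Step 18
Reactants: 29 the triene from step 17
Product: 30 (4R,4aR,7R,8aR)-4a-[(benzyloxy)methyl]-4-{(1E)-2-{trans-4-[(benzyloxy)methyl]cyclohexyl}prop-1-en-1-yl}-2-methyl-7-[(2S)-6-methylhept-5-en-2-yl]-1,4,4a,7,8,8a-hexahydronaphthalene
Conditions: second-generation Grubbs catalyst, (H2IMes)(PCy3)Cl2Ru=CHPh (5 mol %), CH2Cl2 (5 mM), 40 °C
Reagents that add atoms: none
Why: Ring-closing metathesis between the vinyl group and the 1,1-disubstituted methallyl olefin, held cis on ring A, closes ring B as the cis-fused trisubstituted cyclohexene, while the ring A olefin and the two hindered trisubstituted olefins do not compete.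

Step 19
Reactants: 30 the bicyclic bis(benzyl ether) from step 18
Product: 31 (4R,4aR,7R,8aR)-4a-(hydroxymethyl)-4-{(1E)-2-[trans-4-(hydroxymethyl)cyclohexyl]prop-1-en-1-yl}-2-methyl-7-[(2S)-6-methylhept-5-en-2-yl]-1,4,4a,7,8,8a-hexahydronaphthalene
Conditions: lithium 4,4′-di-tert-butylbiphenylide, THF, −78 °C; then H2O
Reagents that add atoms: none
Why: Reductive debenzylation by single-electron transfer cleaves both benzyl ethers and leaves the isolated, non-conjugated olefins untouched.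

Step 20
Reactants: 31 the diol from step 19
Product: 33 (4R,4aR,7R,8aR)-4-{(1E)-2-(trans-4-carboxycyclohexyl)prop-1-en-1-yl}-2-methyl-7-[(2S)-6-methylhept-5-en-2-yl]-1,4,4a,7,8,8a-hexahydronaphthalene-4a-carboxylic acid (target), via dialdehyde 32 (not isolated)
Conditions: 2,2,6,6-tetramethylpiperidin-1-oxyl (0.3 equiv), PhI(OAc)2 (5 equiv), MeCN/H2O (1:1), rt
Reagents that add atoms: water, O
Why: Nitroxyl-catalysed oxidation with a hypervalent iodine co-oxidant takes both primary alcohols through the aldehyde hydrates to the carboxylic acids without affecting the olefins or any stereocentre.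

**Compound list**

1 | (S)-citronellal, (3S)-3,7-dimethyloct-6-enal | CC(C)=CCC[C@H](C)CC=O | starting material
2 | methyl vinyl ketone, but-3-en-2-one | CC(=O)C=C | starting material
3 | (2R,3S)-3,7-dimethyl-2-(3-oxobutyl)oct-6-enal | CC(C)=CCC[C@H](C)[C@@H](CCC(C)=O)C=O | intermediate
4 | (4R)-4-[(2S)-6-methylhept-5-en-2-yl]cyclohex-2-en-1-one | CC(C)=CCC[C@H](C)[C@@H]1C=CC(=O)CC1 | intermediate
5 | lithium (4R)-4-[(2S)-6-methylhept-5-en-2-yl]cyclohexa-1,5-dien-1-olate | CC(C)=CCC[C@H](C)[C@@H]1C=CC(O[Li])=CC1 | intermediate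
6 | (4R,6R)-6-(2-methylprop-2-en-1-yl)-4-[(2S)-6-methylhept-5-en-2-yl]cyclohex-2-en-1-one (4,6-trans) | CC(C)=CCC[C@H](C)[C@@H]1C=CC(=O)[C@@H](CC(C)=C)C1 | intermediate
7 | tributyltin hydride | CCCC[SnH](CCCC)CCCC | starting material
8 | benzyl chloromethyl ether | ClCOCc1ccccc1 | starting material
9 | tributylstannyllithium | CCCC[Sn]([Li])(CCCC)CCCC | intermediate
10 | [(benzyloxy)methyl]tributylstannane | CCCC[Sn](CCCC)(CCCC)COCc1ccccc1 | intermediate
11 | [(benzyloxy)methyl]lithium | [Li]COCc1ccccc1 | intermediate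
12 | (1S,4R,6R)-1-[(benzyloxy)methyl]-6-(2-methylprop-2-en-1-yl)-4-[(2S)-6-methylhept-5-en-2-yl]cyclohex-2-en-1-ol (major C-1 epimer, OH cis to methallyl) | CC(C)=CCC[C@H](C)[C@@H]1C=C[C@](O)(COCc2ccccc2)[C@@H](CC(C)=C)C1 | intermediate
13 | (4R,6R)-3-[(benzyloxy)methyl]-4-(2-methylprop-2-en-1-yl)-6-[(2S)-6-methylhept-5-en-2-yl]cyclohex-2-en-1-one | CC(C)=CCC[C@H](C)[C@@H]1C(=O)C=C(COCc2ccccc2)[C@@H](CC(C)=C)C1 | intermediate
14 | (1R,4R,6R)-3-[(benzyloxy)methyl]-4-(2-methylprop-2-en-1-yl)-6-[(2S)-6-methylhept-5-en-2-yl]cyclohex-2-en-1-ol | CC(C)=CCC[C@H](C)[C@@H]1[C@@H](O)C=C(COCc2ccccc2)[C@@H](CC(C)=C)C1 | intermediate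
15 | trans-cyclohexane-1,4-diyldimethanol | OC[C@H]1CC[C@H](CO)CC1 | starting material
16 | {trans-4-[(benzyloxy)methyl]cyclohexyl}methanol | OC[C@H]1CC[C@H](COCc2ccccc2)CC1 | intermediate
17 | trans-4-[(benzyloxy)methyl]cyclohexane-1-carbaldehyde | O=C[C@H]1CC[C@H](COCc2ccccc2)CC1 | intermediate
18 | trans-1-[(benzyloxy)methyl]-4-ethynylcyclohexane | C#C[C@H]1CC[C@H](COCc2ccccc2)CC1 | intermediate
19 | {(1E)-2-{trans-4-[(benzyloxy)methyl]cyclohexyl}prop-1-en-1-yl}dimethylalane | C[Al](C)/C=C(\C)[C@H]1CC[C@H](COCc2ccccc2)CC1 | intermediate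
20 | lithium butyl{(1E)-2-{trans-4-[(benzyloxy)methyl]cyclohexyl}prop-1-en-1-yl}dimethylalanate | [Li+].CCCC[Al-](C)(C)/C=C(\C)[C@H]1CC[C@H](COCc2ccccc2)CC1 | intermediate
21 | (3E)-4-{trans-4-[(benzyloxy)methyl]cyclohexyl}pent-3-en-1-ol | OCC/C=C(\C)[C@H]1CC[C@H](COCc2ccccc2)CC1 | intermediate
22 | (3E)-4-{trans-4-[(benzyloxy)methyl]cyclohexyl}pent-3-enal | O=CC/C=C(\C)[C@H]1CC[C@H](COCc2ccccc2)CC1 | intermediate
23 | (3E)-4-{trans-4-[(benzyloxy)methyl]cyclohexyl}pent-3-enoic acid | OC(=O)C/C=C(\C)[C@H]1CC[C@H](COCc2ccccc2)CC1 | intermediate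
24 | (1R,4R,6R)-3-[(benzyloxy)methyl]-4-(2-methylprop-2-en-1-yl)-6-[(2S)-6-methylhept-5-en-2-yl]cyclohex-2-en-1-yl (3E)-4-{trans-4-[(benzyloxy)methyl]cyclohexyl}pent-3-enoate | CC(C)=CCC[C@H](C)[C@@H]1[C@@H](OC(=O)C/C=C(\C)[C@H]2CC[C@H](COCc3ccccc3)CC2)C=C(COCc2ccccc2)[C@@H](CC(C)=C)C1 | intermediate
25 | (1E,3E)-trimethylsilyl ketene acetal of 24: 1-[(1R,4R,6R)-cyclohexenyloxy]-1-(trimethylsilyloxy)-4-{trans-4-[(benzyloxy)methyl]cyclohexyl}penta-1,3-diene | CC(C)=CCC[C@H](C)[C@@H]1[C@@H](O/C(O[Si](C)(C)C)=C\C=C(/C)[C@H]2CC[C@H](COCc3ccccc3)CC2)C=C(COCc2ccccc2)[C@@H](CC(C)=C)C1 | intermediate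
26 | trimethylsilyl (2R,3E)-2-{(1R,4R,6R)-1-[(benzyloxy)methyl]-6-(2-methylprop-2-en-1-yl)-4-[(2S)-6-methylhept-5-en-2-yl]cyclohex-2-en-1-yl}-4-{trans-4-[(benzyloxy)methyl]cyclohexyl}pent-3-enoate | CC(C)=CCC[C@H](C)[C@@H]1C=C[C@@](COCc2ccccc2)([C@H](C(=O)O[Si](C)(C)C)/C=C(\C)[C@H]2CC[C@H](COCc3ccccc3)CC2)[C@@H](CC(C)=C)C1 | intermediate
27 | (2R,3E)-2-{(1R,4R,6R)-1-[(benzyloxy)methyl]-6-(2-methylprop-2-en-1-yl)-4-[(2S)-6-methylhept-5-en-2-yl]cyclohex-2-en-1-yl}-4-{trans-4-[(benzyloxy)methyl]cyclohexyl}pent-3-en-1-ol | CC(C)=CCC[C@H](C)[C@@H]1C=C[C@@](COCc2ccccc2)([C@H](CO)/C=C(\C)[C@H]2CC[C@H](COCc3ccccc3)CC2)[C@@H](CC(C)=C)C1 | intermediate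
28 | (2R,3E)-2-{(1R,4R,6R)-1-[(benzyloxy)methyl]-6-(2-methylprop-2-en-1-yl)-4-[(2S)-6-methylhept-5-en-2-yl]cyclohex-2-en-1-yl}-4-{trans-4-[(benzyloxy)methyl]cyclohexyl}pent-3-enal | CC(C)=CCC[C@H](C)[C@@H]1C=C[C@@](COCc2ccccc2)([C@H](C=O)/C=C(\C)[C@H]2CC[C@H](COCc3ccccc3)CC2)[C@@H](CC(C)=C)C1 | intermediate
29 | (3R,4R,6R)-3-[(benzyloxy)methyl]-3-{(3R,4E)-5-{trans-4-[(benzyloxy)methyl]cyclohexyl}hexa-1,4-dien-3-yl}-4-(2-methylprop-2-en-1-yl)-6-[(2S)-6-methylhept-5-en-2-yl]cyclohex-1-ene | CC(C)=CCC[C@H](C)[C@@H]1C=C[C@@](COCc2ccccc2)([C@H](C=C)/C=C(\C)[C@H]2CC[C@H](COCc3ccccc3)CC2)[C@@H](CC(C)=C)C1 | intermediate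
30 | (4R,4aR,7R,8aR)-4a-[(benzyloxy)methyl]-4-{(1E)-2-{trans-4-[(benzyloxy)methyl]cyclohexyl}prop-1-en-1-yl}-2-methyl-7-[(2S)-6-methylhept-5-en-2-yl]-1,4,4a,7,8,8a-hexahydronaphthalene | CC(C)=CCC[C@H](C)[C@@H]1C=C[C@]2(COCc3ccccc3)[C@@H](CC(C)=C[C@@H]2/C=C(\C)[C@H]2CC[C@H](COCc3ccccc3)CC2)C1 | intermediate
31 | (4R,4aR,7R,8aR)-4a-(hydroxymethyl)-4-{(1E)-2-[trans-4-(hydroxymethyl)cyclohexyl]prop-1-en-1-yl}-2-methyl-7-[(2S)-6-methylhept-5-en-2-yl]-1,4,4a,7,8,8a-hexahydronaphthalene | CC(C)=CCC[C@H](C)[C@@H]1C=C[C@]2(CO)[C@@H](CC(C)=C[C@@H]2/C=C(\C)[C@H]2CC[C@H](CO)CC2)C1 | intermediate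
32 | (4R,4aR,7R,8aR)-4-{(1E)-2-(trans-4-formylcyclohexyl)prop-1-en-1-yl}-2-methyl-7-[(2S)-6-methylhept-5-en-2-yl]-1,4,4a,7,8,8a-hexahydronaphthalene-4a-carbaldehyde | CC(C)=CCC[C@H](C)[C@@H]1C=C[C@]2(C=O)[C@@H](CC(C)=C[C@@H]2/C=C(\C)[C@H]2CC[C@H](C=O)CC2)C1 | intermediate
33 | (4R,4aR,7R,8aR)-4-{(1E)-2-(trans-4-carboxycyclohexyl)prop-1-en-1-yl}-2-methyl-7-[(2S)-6-methylhept-5-en-2-yl]-1,4,4a,7,8,8a-hexahydronaphthalene-4a-carboxylic acid | CC(C)=CCC[C@H](C)[C@@H]1C=C[C@]2(C(=O)O)[C@@H](CC(C)=C[C@@H]2/C=C(\C)[C@H]2CC[C@H](C(=O)O)CC2)C1 | target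

**Totals and risks**

Total step count: 20. Longest linear sequence: 13 steps (steps 1–3, 5–7, 14–20; the fragment 2 branch, steps 8–13 then 14–20, is equally long). The stannane branch is step 4.

Most likely to fail, with fallbacks:

Step 3 (trans selectivity of the α′-methallylation; the kinetic axial product is the less stable epimer). If the trans:cis ratio is poor, the centre is set by auxiliary control instead. The fallback sets out from enone 4, which is condensed with (R)-1-amino-2-(methoxymethyl)pyrrolidine to give the hydrazone F1. Its lithium azaenolate (LiN(i-Pr)2, THF, −78 °C) is alkylated with 3-bromo-2-methylprop-1-ene on the face dictated by the chelated auxiliary to give the alkylated hydrazone F2. Two-phase hydrolysis with aqueous oxalic acid then returns ketone 6, where the route is rejoined before step 5.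

Step 15 (Ireland–Claisen to a congested quaternary carbon, with the adjacent centre depending on ketene acetal geometry and chair/boat preference). If conversion or the C-2 epimer ratio is poor, the same bond is made by an aliphatic Claisen rearrangement of an enol ether of fixed geometry. The fallback sets out from alkyne 18 and alcohol 14. Alane 19, made from 18 as in step 11, is trapped with paraformaldehyde to give the allylic alcohol F3, and MnO2 oxidation gives the enal F4. Stork–Zhao olefination ((iodomethyl)triphenylphosphonium iodide, NaN(SiMe3)2, THF, −78 °C) gives the (1Z,3E)-dienyl iodide F5. Copper-catalysed C–O coupling with 14 (CuI, 3,4,7,8-tetramethyl-1,10-phenanthroline, Cs2CO3, toluene, 80 °C) gives the allyl (Z)-dienyl ether F6. Heating F6 in xylene at 140 °C brings about the rearrangement through the chair with the alkenyl group axial and delivers aldehyde 28 directly, where the route is rejoined before step 17.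

Step 17 (methylenation of aldehyde 28, whose α-hydrogen is both allylic and α to the carbonyl, so the basic ylide may epimerise or conjugate it). The fallback is a Peterson olefination that sets out from 28. The non-basic organocerium reagent from Me3SiCH2MgCl and CeCl3 (THF, −78 °C) adds to give the β-hydroxysilane F7, and syn-elimination with KH in THF gives triene 29, where the route is rejoined before step 18.

**Further compounds**

F1 | step 3 | (R)-1-amino-2-(methoxymethyl)pyrrolidine hydrazone of enone 4 | CC(C)=CCC[C@H](C)[C@@H]1C=CC(=NN2CCC[C@@H]2COC)CC1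
F2 | step 3 | (R)-1-amino-2-(methoxymethyl)pyrrolidine hydrazone of ketone 6 | CC(C)=CCC[C@H](C)[C@@H]1C=CC(=NN2CCC[C@@H]2COC)[C@@H](CC(C)=C)C1
F3 | step 15 | (2E)-3-{trans-4-[(benzyloxy)methyl]cyclohexyl}but-2-en-1-ol | OC/C=C(\C)[C@H]1CC[C@H](COCc2ccccc2)CC1
F4 | step 15 | (2E)-3-{trans-4-[(benzyloxy)methyl]cyclohexyl}but-2-enal | O=C/C=C(\C)[C@H]1CC[C@H](COCc2ccccc2)CC1
F5 | step 15 | (1Z,3E)-1-iodo-4-{trans-4-[(benzyloxy)methyl]cyclohexyl}penta-1,3-diene | I/C=C\C=C(/C)[C@H]1CC[C@H](COCc2ccccc2)CC1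
F6 | step 15 | (1Z,3E)-4-{trans-4-[(benzyloxy)methyl]cyclohexyl}penta-1,3-dien-1-yl (1R,4R,6R)-3-[(benzyloxy)methyl]-4-(2-methylprop-2-en-1-yl)-6-[(2S)-6-methylhept-5-en-2-yl]cyclohex-2-en-1-yl ether | CC(C)=CCC[C@H](C)[C@@H]1[C@@H](O/C=C\C=C(/C)[C@H]2CC[C@H](COCc3ccccc3)CC2)C=C(COCc2ccccc2)[C@@H](CC(C)=C)C1
F7 | step 17 | (3R,4E)-3-{(1R,4R,6R)-1-[(benzyloxy)methyl]-6-(2-methylprop-2-en-1-yl)-4-[(2S)-6-methylhept-5-en-2-yl]cyclohex-2-en-1-yl}-5-{trans-4-[(benzyloxy)methyl]cyclohexyl}-1-(trimethylsilyl)hex-4-en-2-ol (carbinol epimers) | CC(C)=CCC[C@H](C)[C@@H]1C=C[C@@](COCc2ccccc2)([C@H](C(O)C[Si](C)(C)C)/C=C(\C)[C@H]2CC[C@H](COCc3ccccc3)CC2)[C@@H](CC(C)=C)C1
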